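(The runs stem from a simulated flask on assumed constants.)

4 questions hang on 3 new flasks: who holds most at 40 h, and how much mono adduct beta holds.

| flask | starting material | coupling partner | remark | time |
|---|---|---|---|---|
| Saturday's | 0.16 M | 0.61 equiv | run made earlier |  |
| Monday's | 0.16 M | 1 equiv | run made earlier |  |
| Wednesday's | 0.16 M | 2.7 equiv | run made earlier |  |
| beta | 0.16 M | 2.50 equiv |  | 40 h |
| gamma | 0.16 M | 0.500 equiv |  | 40 h |
| zeta | 0.16 M | 1.20 equiv |  | 40 h |

- Saturday's (time / h: mono adduct / %, double product / %, starting material / %): 1.50: 4.0, 0.5, 70.1; 3.00: 4.7, 2.1, 67.1; 6.00: 10.1, 0.5, 66.7; 10.0: 13.5, 1.2, 61.6; 20.0: 22.9, 3.0, 54.1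
- Monday's (time / h: mono adduct / %, double product / %, starting material / %): 1.50: 4.0, 0, 70.0; 3.00: 9.8, 1.3, 65.4; 6.00: 14.1, 0, 61.1; 10.0: 20.5, 0.9, 55.7; 20.0: 35.2, 4.1, 45.9
- Wednesday's (time / h: mono adduct / %, double product / %, starting material / %): 2.00: 14.4, 0.3, 61.5; 5.00: 30.3, 1.0, 48.4; 10.0: 45.6, 5.0, 34.1; 15.0: 52.8, 9.4, 26.8; 20.0: 55.7, 16.3, 19.8

(each reading ± 1 percentage point)

- which of these holds the largest part of the starting material at the end of beta (starting material / double product / mono adduct)
- which of these holds the largest part of the starting material at the end of gamma (starting material / double product / mono adduct)
- which of these holds the largest part of the starting material at the end of zeta (starting material / double product / mono adduct)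
- amount of mono adduct at the end of beta, in percent of the starting material charged

- what is said of double product includes crystals
- crystals is a solid; its amount is given per volume of the solution
- the analysis behind the earlier runs scatters by 1 percentage point, standard deviation
- steps under discussion: starting material + coupling partner -> mono adduct; coupling partner + mono adduct -> double product; crystals <-> double product; starting material <-> dormant form

**Fastest rung.** At 1.50 h, starting material reads 70.1% in Saturday's run and 70.0% in Monday's, though the partner loadings differ. Monday's balance is short by 26.0%. I read that gap as dormant form, already in place by the first sample.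

**Coupling rung.** Coupling takes tens of hours: in Wednesday's run, starting material goes from 34.1% at 10.0 h to 19.8% at 20.0 h.

**Slowest rung.** Double product follows behind mono adduct. I assume each step goes with the product of its two reactants. Both steps take one coupling partner, so it cancels from mono adduct made over mono adduct used. Replacing the curves by their means over Wednesday's run from 5.00 h on, mono adduct made (its gain plus double product's) is 41 percentage points and mono adduct used is 15 points. The mean mono adduct is 47.1% and the mean starting material 31.7%, so the holding ratio reads 3.96: this is the mono adduct to starting material ratio at which mono adduct is made as fast as it is used (a selectivity factor). From 10.0 h on, the same means give 3.64, and I accept that spread as the error.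

**My reckoning.** The holding level, this ratio times the starting material present, is 78.4% at the end of Wednesday's run, above its mono adduct of 55.7%. Continuing that run's decay to 40 h leaves 6.68% and a level of 26.4%, below that mono adduct. Taking Wednesday's run as a stand-in for beta, I expect beta's mono adduct past its top at about 55.7%.

**The forecast.** “Integrating by hand while depleting the partner”, it gives mono adduct for beta, starting material for gamma and mono adduct for zeta, with 54% of mono adduct in beta (47% to 59%).

    starting material + coupling partner → mono adduct (k = 7.00 × 10⁻⁵ M⁻¹ s⁻¹)
    coupling partner + mono adduct → double product (k = 1.60 × 10⁻⁵ M⁻¹ s⁻¹)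
    crystals ⇌ double product, rate k3*(cs3 - [double product]) while solid is left; crystals form when [double product] > cs3 (solubility = 25.0 mM, k = 0.00320 s⁻¹)
    starting material ⇌ dormant form (K = 0.390, k = 1.90 × 10⁻⁴ s⁻¹)

**The result.** Beta gives 57.5% of mono adduct, with mono adduct, starting material and mono adduct holding most in beta, gamma and zeta, as forecast. Beta's 13.6% of crystals at 40.0 h leave that mono adduct unchanged. The holding level in beta is 37.4%, below its mono adduct, so the ratio puts made over used at 0.650; beta itself shows 0.719.

**Second flask.** With 4.20 equiv of coupling partner, that neighbour keeps 1.89% of starting material, a holding level of 7.48%, so I expect its mono adduct to stand well below beta's holding level. It stands at 41.9%, less than beta's, and double product holds most.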